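**Retrosynthetic overview**

1. The target is the 4-hydroxy-3-methoxybenzoate of (1R,2Z,9E)-2,5,5,9-tetramethylcycloundeca-2,9-dien-1-ol; the phenol is unmasked last (aryl acetate), and the ester is put on the acyclic alcohol before the ring is closed.
2. Key disconnection: ring bond C6–C7, formed as a C6=C7 alkene by ring-closing metathesis of an acyclic tetraene ester and then saturated with diimide; this eleven-membered carbocycle is the only ring formed (step 9).
3. Enabling feature: C6–C7 lies in the saturated C6–C7–C8 segment between quaternary C5 and alkene carbon C9, the one ring bond without stereochemical information, so an E/Z mixture from the closure converges on one product. The resident C2=C3 and C9=C10 alkenes are trisubstituted and should be spectators in both metathesis and diimide reduction, and the C5 gem-dimethyl group pre-folds the chain.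
4. Acyclic precursor: C1–C2 bond by addition of a Z-vinyllithium (Stork–Zhao-type iodo-olefination) to a β,γ-unsaturated aldehyde (E-alkene from Negishi carboalumination); C1 (R) is set by oxidation and Corey–Bakshi–Shibata reduction.

Key step: step 9

Remark: ring atoms are numbered C1 (carbinol carbon), C2=C3 (Z-alkene), C5 (quaternary), C9=C10 (E-alkene), C11; chain C7 of the acyclic intermediates becomes ring C1. Pent-1-en-4-yne, methyl 3,3-dimethylpent-4-enoate and 4-acetoxy-3-methoxybenzoic acid are taken as purchasable.

**Route**

Step 1
Reactants: 1 pent-1-en-4-yne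
Product: 4 (3E)-4-methylhepta-3,6-dien-1-ol, via alkenyl(dimethyl)alane 2 (not isolated), via lithium alkenylalanate 3 (not isolated)
Conditions: AlMe3 (2.0 equiv), Cp2ZrCl2 (0.25 equiv), CH2Cl2, 0 °C → rt; volatiles removed; n-BuLi (1.0 equiv), hexane/THF, −30 °C; oxirane, −30 °C → rt; aq. NH4Cl
Reagents that add atoms: trimethylaluminium C[Al](C)C; oxirane C1CO1
Why: Negishi carboalumination adds methyl and aluminium syn across the terminal alkyne only (the isolated alkene should stay inert), and the derived alanate opens oxirane with retention at the alkenyl carbon, which fixes the 3E trisubstituted alkene.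

Step 2
Reactants: 4 (3E)-4-methylhepta-3,6-dien-1-ol
Product: 5 (3E)-4-methylhepta-3,6-dienal
Conditions: Dess–Martin periodinane (1.2 equiv), pyridine, CH2Cl2, 0 °C → rt; used crude
Reagents that add atoms: none
Why: Dess–Martin oxidation under buffered, non-basic conditions should give the β,γ-unsaturated aldehyde without migration of the C3=C4 alkene into conjugation.

Step 3
Reactants: 6 methyl 3,3-dimethylpent-4-enoate
Product: 7 3,3-dimethylpent-4-enal
Conditions: i-Bu2AlH (1.05 equiv), CH2Cl2, −78 °C; MeOH, then aq. potassium sodium tartrate (KNaC4H4O6)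
Reagents that add atoms: none
Why: Partial ester reduction with i-Bu2AlH at −78 °C should stop at the aluminium hemiacetal, which releases the aldehyde on work-up; no stereocentre is involved.

Step 4
Reactants: 7 3,3-dimethylpent-4-enal
Product: 8 (5Z)-6-iodo-3,3-dimethylhepta-1,5-diene
Conditions: EtPPh3I, n-BuLi, THF, 0 °C → rt; I2, −78 °C; NaN(SiMe3)2, −78 → −20 °C; then 7, −78 °C → rt
Reagents that add atoms: ethyltriphenylphosphonium iodide CC[P+](c1ccccc1)(c1ccccc1)c1ccccc1.[I-]; iodine I-I
Why: Stork–Zhao-type Wittig iodo-olefination with the non-stabilised α-iodo ylide is kinetically controlled and should place iodine cis to the alkyl chain, giving the Z-vinyl iodide that encodes the C2=C3 geometry of the ring.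

Step 5
Reactants: 8 (5Z)-6-iodo-3,3-dimethylhepta-1,5-diene; 5 (3E)-4-methylhepta-3,6-dienal
Product: 10 rac-(4E,8Z)-4,8,11,11-tetramethyltrideca-1,4,8,12-tetraen-7-ol, via vinyllithium 9 (not isolated)
Conditions: t-BuLi (2.0 equiv), Et2O, −78 °C; then 5, −78 °C; aq. NH4Cl
Reagents that add atoms: none
Why: Iodine–lithium exchange should proceed with retention of alkene geometry and 1,2-addition of the vinyllithium to the aldehyde at −78 °C should outrun enolisation; the carbinol centre is formed as a racemate on purpose and corrected in steps 6 and 7.

Step 6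
Reactants: 10 rac-(4E,8Z)-4,8,11,11-tetramethyltrideca-1,4,8,12-tetraen-7-ol
Product: 11 (4E,8Z)-4,8,11,11-tetramethyltrideca-1,4,8,12-tetraen-7-one
Conditions: Dess–Martin periodinane (1.3 equiv), pyridine, CH2Cl2, 0 °C
Reagents that add atoms: none
Why: Dess–Martin oxidation of the secondary allylic alcohol under buffered conditions should give the enone without Z to E isomerisation and without conjugation of the skipped C4=C5 alkene.

Step 7
Reactants: 11 (4E,8Z)-4,8,11,11-tetramethyltrideca-1,4,8,12-tetraen-7-one
Product: 12 (4E,7R,8Z)-4,8,11,11-tetramethyltrideca-1,4,8,12-tetraen-7-ol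
Conditions: (S)-2-methyl-CBS-oxazaborolidine (0.5 equiv), catecholborane (1.5 equiv), toluene, −78 °C
Reagents that add atoms: none
Why: Corey–Bakshi–Shibata reduction: the (S)-oxazaborolidine should treat the branched Z-alkenyl group as the large and the CH2 arm as the small substituent and deliver hydride to the face that gives the 7R alcohol, while catecholborane leaves the four C=C bonds untouched at this temperature.

Step 8
Reactants: 12 (4E,7R,8Z)-4,8,11,11-tetramethyltrideca-1,4,8,12-tetraen-7-ol; 13 4-acetoxy-3-methoxybenzoic acid
Product: 14 (4E,7R,8Z)-4,8,11,11-tetramethyltrideca-1,4,8,12-tetraen-7-yl 4-acetoxy-3-methoxybenzoate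
Conditions: N,N'-diisopropylcarbodiimide (1.5 equiv), DMAP (0.3 equiv), CH2Cl2, 0 °C → rt
Reagents that add atoms: none
Why: Steglich esterification (carbodiimide activation with DMAP acyl transfer) acylates the secondary allylic alcohol without breaking its C–O bond, so the 7R configuration is retained.

Step 9
Reactants: 14 (4E,7R,8Z)-4,8,11,11-tetramethyltrideca-1,4,8,12-tetraen-7-yl 4-acetoxy-3-methoxybenzoate
Product: 15 (1R,2Z,9E)-2,5,5,9-tetramethylcycloundeca-2,6,9-trien-1-yl 4-acetoxy-3-methoxybenzoate (C6=C7 geometry not controlled; either isomer serves)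
Conditions: second-generation Hoveyda–Grubbs catalyst RuCl2(H2IMes)(=CH-C6H4-2-O-i-Pr) (10 mol %), 1,4-benzoquinone (20 mol %), toluene (1 mM), 80 °C, slow addition of 14, argon sparge
Reagents that add atoms: none
Why: Ruthenium-carbene olefin metathesis (ring-closing metathesis): the catalyst loads on the unhindered allyl terminus, the alkylidene undergoes intramolecular [2+2] cycloaddition and cycloreversion with the vinyl group on the quaternary carbon, and ethene leaves and drives the equilibrium. The closest known reaction type is macrocyclic ring-closing metathesis of α,ω-dienes to ten- to twelve-membered carbocycles that already contain trisubstituted alkenes. The only ring, the eleven-membered carbocycle, is closed end to end between the two chain termini (chain C2 and C12 become ring C7 and C6). No stereocentre is formed; the geometry of the new C6=C7 alkene is left open because both isomers converge in step 10, and C1 (R) and the two trisubstituted alkenes are carried through unchanged. The step needs chemoselectivity for the two monosubstituted alkenes and cyclisation over oligomerisation: the C2=C3 and C9=C10 alkenes are trisubstituted and expected to be spectators, the C5 gem-dimethyl group (Thorpe–Ingold effect) and the two rigid alkenes fold the chain, and high dilution with slow addition suppresses intermolecular metathesis. 1,4-Benzoquinone intercepts ruthenium hydrides so that the skipped diene does not migrate into conjugation.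

Step 10
Reactants: 15 (1R,2Z,9E)-2,5,5,9-tetramethylcycloundeca-2,6,9-trien-1-yl 4-acetoxy-3-methoxybenzoate
Product: 16 (1R,2Z,9E)-2,5,5,9-tetramethylcycloundeca-2,9-dien-1-yl 4-acetoxy-3-methoxybenzoate
Conditions: 2-nitrobenzenesulfonohydrazide (excess, in portions), Et3N, CH2Cl2, rt
Reagents that add atoms: none
Why: Diimide reduction (concerted syn transfer of two hydrogens from HN=NH) is strongly sensitive to alkene substitution, so the strained 1,2-disubstituted C6=C7 bond should be saturated while the two trisubstituted ring alkenes, the allylic ester and the arene remain; both C6=C7 isomers give the same product.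

Step 11
Reactants: 16 (1R,2Z,9E)-2,5,5,9-tetramethylcycloundeca-2,9-dien-1-yl 4-acetoxy-3-methoxybenzoate
Product: 17 (1R,2Z,9E)-2,5,5,9-tetramethylcycloundeca-2,9-dien-1-yl 4-hydroxy-3-methoxybenzoate
Conditions: K2CO3 (cat.), MeOH, 0 °C
Reagents that add atoms: none
Why: Base-catalysed methanolysis (transesterification) should cleave the activated aryl acetate much faster than the hindered, electron-rich secondary benzoate, freeing the phenol without touching C1.

**Compound list**

1 | pent-1-en-4-yne | C=CCC#C | starting material
2 | dimethyl[(1E)-2-methylpenta-1,4-dien-1-yl]alane (not isolated) | C=CC/C(C)=C/[Al](C)C | intermediate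
3 | lithium butyl(dimethyl)[(1E)-2-methylpenta-1,4-dien-1-yl]alanate (not isolated) | [Li+].C=CC/C(C)=C/[Al-](C)(C)CCCC | intermediate
4 | (3E)-4-methylhepta-3,6-dien-1-ol | OCC/C=C(\C)CC=C | intermediate
5 | (3E)-4-methylhepta-3,6-dienal | O=CC/C=C(\C)CC=C | intermediate
6 | methyl 3,3-dimethylpent-4-enoate | COC(=O)CC(C)(C)C=C | starting material
7 | 3,3-dimethylpent-4-enal | O=CCC(C)(C)C=C | intermediate
8 | (5Z)-6-iodo-3,3-dimethylhepta-1,5-diene | C=CC(C)(C)C/C=C(\I)C | intermediate
9 | [(2E)-5,5-dimethylhepta-2,6-dien-2-yl]lithium, geometry of 8 retained (not isolated) | C=CC(C)(C)C/C=C(\[Li])C | intermediate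
10 | rac-(4E,8Z)-4,8,11,11-tetramethyltrideca-1,4,8,12-tetraen-7-ol | OC(C/C=C(\C)CC=C)/C(=C\CC(C=C)(C)C)C | intermediate
11 | (4E,8Z)-4,8,11,11-tetramethyltrideca-1,4,8,12-tetraen-7-one | O=C(C/C=C(\C)CC=C)/C(=C\CC(C=C)(C)C)C | intermediate
12 | (4E,7R,8Z)-4,8,11,11-tetramethyltrideca-1,4,8,12-tetraen-7-ol | O[C@H](C/C=C(\C)CC=C)/C(=C\CC(C=C)(C)C)C | intermediate
13 | 4-acetoxy-3-methoxybenzoic acid | COc1cc(C(=O)O)ccc1OC(C)=O | starting material
14 | (4E,7R,8Z)-4,8,11,11-tetramethyltrideca-1,4,8,12-tetraen-7-yl 4-acetoxy-3-methoxybenzoate | COc1cc(C(=O)O[C@H](C/C=C(\C)CC=C)/C(=C\CC(C=C)(C)C)C)ccc1OC(C)=O | intermediate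
15 | (1R,2Z,9E)-2,5,5,9-tetramethylcycloundeca-2,6,9-trien-1-yl 4-acetoxy-3-methoxybenzoate (C6=C7 geometry open) | COc1cc(C(=O)O[C@@H]2C/C=C(\C)CC=CC(C)(C)C/C=C\2C)ccc1OC(C)=O | intermediate
16 | (1R,2Z,9E)-2,5,5,9-tetramethylcycloundeca-2,9-dien-1-yl 4-acetoxy-3-methoxybenzoate | COc1cc(C(=O)O[C@@H]2C/C=C(\C)CCCC(C)(C)C/C=C\2C)ccc1OC(C)=O | intermediate
17 | (1R,2Z,9E)-2,5,5,9-tetramethylcycloundeca-2,9-dien-1-yl 4-hydroxy-3-methoxybenzoate | COc1cc(C(=O)O[C@@H]2C/C=C(\C)CCCC(C)(C)C/C=C\2C)ccc1O | target

**Step count and risks**

Total steps: 11. Longest linear sequence: 9 steps (steps 1, 2, 5–11 or steps 3, 4, 5–11).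

Steps most likely to fail:

1. Step 9. Intermolecular metathesis (oligomerisation) and ruthenium-hydride migration of the skipped diene may outpace closure of the strained eleven-membered ring, with the bulky aroyloxy group at C1 disfavouring the folded conformer. The fallback sets out from ketone 11 and comes back at 15. The same ring-closing metathesis is run one oxidation level earlier on 11, where C1 is planar and carries no ester, to give (2Z,9E)-2,5,5,9-tetramethylcycloundeca-2,6,9-trien-1-one F1. Corey–Bakshi–Shibata reduction of this ring enone ((S)-oxazaborolidine, catecholborane, toluene, −78 °C) should then give (1R,2Z,9E)-2,5,5,9-tetramethylcycloundeca-2,6,9-trien-1-ol F2, and Steglich esterification of the latter with 13 returns to 15. Ring closure and creation of the stereocentre thus change order.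

2. Step 10. Diimide may also attack the strained trisubstituted ring alkenes (over-reduction), or may react sluggishly at C6=C7 because of shielding by the C5 gem-dimethyl group. The fallback sets out from 15 and comes back at 16: homogeneous hydrogenation with RhCl(PPh3)3 under H2 (1 atm, benzene/EtOH, rt), in which selectivity comes from olefin coordination to the metal (disubstituted far ahead of trisubstituted) instead of a bimolecular pericyclic hydrogen transfer. New compounds on this path: none F0.

3. Step 7. The skipped C4=C5 alkene may migrate into conjugation or the Z-enone may isomerise during the oxidation and reduction sequence, and facial discrimination by the oxazaborolidine may be incomplete. The fallback sets out from 5 and 8 and comes back at 12: asymmetric Nozaki–Hiyama–Kishi coupling (CrCl2, NiCl2 (cat.), chiral oxazoline–sulfonamide ligand, Et3N, THF) should form the carbinol centre directly under reagent control with retention of the Z-vinyl geometry, so that neither 10 nor 11 is needed. New compounds on this path: none F0.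

**Further compounds**

F1 | step 9 | (2Z,9E)-2,5,5,9-tetramethylcycloundeca-2,6,9-trien-1-one (C6=C7 geometry open) | O=C1C/C=C(\C)CC=CC(C)(C)C/C=C\1C
F2 | step 9 | (1R,2Z,9E)-2,5,5,9-tetramethylcycloundeca-2,6,9-trien-1-ol (C6=C7 geometry open) | O[C@@H]1C/C=C(\C)CC=CC(C)(C)C/C=C\1C
F0 | step 10 | none | none
F0 | step 7 | none | none
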